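The numbers in the tables are simulated on assumed constants.

3.0 d at 0.23 M has to be read against the teal run, which has gone further than the green run so far.

| flask | substrate | remark | time |
|---|---|---|---|
| green | 0.23 M | the very flask that is asked about, followed so far |  |
| teal | 0.46 M | run made earlier |  |
| flask | 0.23 M |  | 3.0 d |

| run | time / h | side product / % | target / % | substrate / % |
|---|---|---|---|---|
| green | 0.500 | 0 | 0 | 100 |
| green | 1.00 | 0 | 0 | 97 |
| green | 2.50 | 3 | 0 | 93 |
| green | 6.00 | 3 | 0 | 83 |
| teal | 8.00 | 0 | 3 | 79 |
| teal | 15.0 | 3 | 18 | 56 |
| teal | 20.0 | 2 | 37 | 36 |
| teal | 30.0 | 3 | 69 | 7 |

(each reading ± 1.5 percentage points)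

* concentration of side product at 3.0 d, in M
* concentration of target at 3.0 d, in M

- in percentages every species weighs as the substrate in it: one side product counts as two

In the teal run the fractional loss of substrate rose from 0.0884 h⁻¹ to 0.164 h⁻¹ over its last two intervals, twice over, and mean target also rose twice over. So in the teal run the loss reads as following c_target, as in self-acceleration (autocatalysis). At equal percentages c_target scales with the charge, so that stretch is taken here to run on charge times time. For the green flask this gives 36.0 h as teal-equivalent time, the time multiplied by the flask's charge and divided by the teal charge. The rule is rough at the start, where the early losses, 0.0311 h⁻¹ in green and 0.0295 h⁻¹ in teal, do not scale with charge.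

The last teal reading, at 30.0 h, lies before that time: target 69%, substrate 7%. The part of the teal charge found in no measured species stayed level within the scatter, 23.0% at 15.0 h and 21.0% at 30.0 h. Keeping that gap and turning the remaining substrate into target, the reckoning here gives c_target near 0.175 M. Side product at 3%, counted double, gives 0.00345 M.

The forecast says 0.205 M target and 0.0045 M side product, with the hidden material “leaving only a few percent”. It stands higher than this reckoning on both.

The flask gives 0.178 M target and 0.00351 M side product, and at 3.00 d the dormant form still holds 14.5% of the charge.

    substrate + target → 2 target (k = 0.690 M⁻¹ h⁻¹)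
    substrate → target (k = 0.00130 h⁻¹)
    substrate + target → side product (k = 0.0140 M⁻¹ h⁻¹)
    substrate ⇌ dormant form (K = 0.710, k = 0.0270 h⁻¹)

At 3.00 d, a teal-equivalent time of 36.0 h, the flask holds 77.4% target, more than the last teal reading. The same flask left until 30 h has a teal-equivalent time of 15.0 h, where the teal reading shows 18% target. That flask holds 21.6%, more than that reading, which is a c_target of 0.0498 M.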